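Target numbering (daucane) is used for every bicyclic compound: C1 is the quaternary ring-fusion carbon (methyl C15), C2–C3 are CH2, C4 is the carbinol carbon (isopropyl C11–C13), C5 is the ring-fusion CH, C6 carries the ester oxygen, C7 is CH2, C8 carries methyl C14, C9 is CH, C10 is CH2. "β" means the face of the C15 methyl group.

## Analysis of the target

The target is the 4-hydroxy-3-methoxybenzoate of a daucane diol epoxide: a bicyclo[5.3.0]decane whose cyclopentane (C1–C5) and cycloheptane (C5–C10, C1) share the C1–C5 bond. The SMILES encodes 1R,4R,5S,6R,8R,9S. That is a trans ring fusion (C15 methyl β, H-5 α), the C4 hydroxyl and the C6 acyloxy group both β (syn to the angular methyl, with isopropyl and H-6 α), and the epoxide oxygen α (anti to the angular methyl). C1, C5, C4 and C6 are contiguous, so one quaternary centre and a fully substituted triad sit on four adjacent ring atoms, and the C6 oxygen is pseudo-axial and 1,3-syn to the angular methyl, which makes it hard to acylate. Sensitive groups are the trisubstituted epoxide (acid), the tertiary alcohol β to the C6 oxygen (dehydration, and retro-aldol whenever C6 is a ketone), the free phenol, and the C8=C9 bond, which is β,γ to C6 and can migrate into conjugation at the ketone stage. The hard parts are the quaternary C1 at the fusion of a seven-membered ring, the trans-hydroazulene, the exact position of the trisubstituted alkene, and the configuration of C4/C5/C6 relative to C1. The feature that the route uses is the sequence C5–C6(O)–C7–C8=C9: with C6 at the enol level, ring atoms C5=C6–C7–C8=C9 form a cyclohepta-1,4-diene whose allylic terminus is the quaternary C1. That is the retron of a cis-divinylcyclopropane rearrangement.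

## Retrosynthetic reasoning

20 ⇒ 19 ⇒ 18. The phenol is unmasked last by aminolysis of its acetate, and the acid-labile epoxide is introduced just before, on alkene 18. The C8–O and C9–O bonds are cut there because both β-face neighbours of the alkene (the angular methyl and the C6 aroyloxy group) should send a peracid to the α face, so C8 and C9 are set together by the substrate.

18 ⇒ 15 + 17. The ester C6–O(acyl) bond is cut. Diol 15 has one acylable hydroxyl (the tertiary C4 hydroxyl is inert), and acid chloride 17 comes in one step from commercial acid 16. The forward step must acylate a hindered axial alcohol without touching the aryl acetate.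

15 ⇒ 13 ⇒ 12. The C14 methyl group is traced back to a methyl ester on C8. This costs two reductive steps, and is accepted because the ester is the acceptor group that the carbenoid of the key step needs. The forward steps must remove the allylic oxygen without moving the C8=C9 bond.

12 ⇒ 11 ⇒ 10 ⇒ 9. The C4/C5/C6 triad is traced to the flat dienone 9. C5–H comes from reductive opening of a 4β,5β-epoxide, C4–O from hydroxyl-directed epoxidation, and C6 from a catalyst-controlled ketone reduction. Each centre is relayed from the one before, and all are relayed from C1. No carbonyl addition has to choose a face of C4 while C5 is still sp2, where the two faces of C4 differ only by the C15 methyl against the C10 methylene on C1.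

9 ⇒ 7. The C4–isopropyl bond is cut in a 1,2-addition to a vinylogous ester, followed by acidic transposition through 8. Cutting here turns the 1,3-dioxygen pattern delivered by the key step (C4=O, C6–OEt) into exactly the enone needed, and the stereocentre formed in the addition does not matter.

7 ⇒ 6 ⇒ 3 + 5 (key disconnection). The seven-membered ring is cut at C1–C10 and C7–C8. The C1–C10 bond, the quaternary centre and the ring arise from the [3,3] shift of cis-divinylcyclopropane 6. Compound 6 arises by enantioselective cyclopropanation of the 1-ethoxyvinyl group of diene 3 (C7=C6, C5=C1, C4=O) with the vinylcarbenoid from 5 (C8 with its ester carbon C14, C9=C10). This single operation is to deliver the hydroazulene, the only stereocentre that cannot be corrected later, the C8=C9 alkene in its final position, and differentiated oxygen at C4 and C6.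

3 ⇒ 1 + 2 and 5 ⇒ 4. The diene is cut at the C5–C6 bond (cross-coupling of a bromoenone with an alkoxyvinylstannane), and the diazo ester at C8=N2 (diazo transfer). Both precursors of the key step are one step from commercial materials.

## Alternatives that were turned down

Alternative 1: ring-closing metathesis at C8=C9 (the textbook route). The second-generation Grubbs catalyst would close diene A1, a cyclopentane already carrying C1, C4, C5 and C6 with allyl and methallyl arms, to diol 15. The metathesis forms the least demanding bond and sets no stereocentre, so all four centres of A1 must be built one at a time on a flexible cyclopentane. The quaternary C1 would need conjugate allylation of a β-methylcyclopentenone, where allyl nucleophiles prefer 1,2-addition. C5/C6 would need an aldol with a β,γ-unsaturated aldehyde that isomerises easily, and C4 an isopropyl addition to a retro-aldol-prone β-hydroxy ketone. The way to A1 would be at least as long as the whole present route.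

Alternative 2: rhodium-catalysed (5+2) cycloaddition of a vinylcyclopropane with a tethered alkene, cutting C1–C5 and C9–C10. With [Rh(CO)2Cl]2, the siloxy-vinylcyclopropane A2 would close both rings at once to cycloadduct A3. The five-carbon unit places its new alkene at C6=C7 and leaves C8–C9 saturated, so the target's C8=C9 bond would have to be introduced afterwards at an unactivated position. Alkene tethers of this kind normally give the cis ring fusion, whereas A3 must be trans. A2 also needs an enantioselective tertiary alcohol and a trans-disubstituted cyclopropane whose C8 stereocentre is later destroyed.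

Alternative 3: intramolecular aldol closure of the five-membered ring at C4–C5. Base would cyclise the cycloheptenone A4, which carries an isopropyl ketone side chain on quaternary C1, to the hydroxy ketone A5. Attack of the planar C5 enolate next to C1 must be axial with the tether equatorial, which gives the cis-fused isomer. The reaction is reversible, so C4 would be set by equilibration and not by design, and the basic medium invites migration of the C8=C9 bond into conjugation. A4 also still needs its own asymmetric quaternary centre on a seven-membered ring, so nothing is simplified.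

Key step: step 3

Assumption: the sense of induction of Rh2(S-DOSP)4 with diene 3 is taken from the accepted model for vinylcarbenoid cyclopropanation of monosubstituted alkenes; should 7 form in the 8aS series, Rh2(R-DOSP)4 is used and nothing else changes.

## Route

Step 1
Reactants: 1 2-bromo-3-methylcyclopent-2-en-1-one; 2 tributyl(1-ethoxyethenyl)stannane
Product: 3 2-(1-ethoxyethenyl)-3-methylcyclopent-2-en-1-one
Conditions: Pd(PPh3)4 (5 mol %), CuI (10 mol %), toluene, 90 °C; aqueous KF work-up, Et3N-deactivated silica
Reagents that add atoms: none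
Why: Stille coupling of an α-bromoenone with a 1-alkoxyvinylstannane (oxidative addition of zerovalent palladium into the vinylic C–Br bond, transmetallation, reductive elimination) should give the 2-alkoxydiene directly; base-washed handling keeps the enol ether from hydrolysing. No stereocentre is formed.

Step 2
Reactants: 4 methyl but-3-enoate
Product: 5 methyl 2-diazobut-3-enoate
Conditions: 4-acetamidobenzenesulfonyl azide, DBU, MeCN, 0 °C; extracted into pentane and used cold at once
Reagents that add atoms: 4-acetamidobenzenesulfonyl azide, CC(=O)Nc1ccc(cc1)S(=O)(=O)N=[N+]=[N-]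
Why: Regitz-type diazo transfer to the dienolate of a β,γ-unsaturated ester, whose α-CH2 is activated by both the ester and the vinyl group. Compound 5 slowly cyclises to a pyrazole, so it is not stored.

Step 3
Reactants: 3 2-(1-ethoxyethenyl)-3-methylcyclopent-2-en-1-one; 5 methyl 2-diazobut-3-enoate
Product: 7 methyl (8aR)-4-ethoxy-8a-methyl-3-oxo-1,2,3,5,8,8a-hexahydroazulene-6-carboxylate, via cis-divinylcyclopropane 6 (not isolated)
Conditions: Rh2(S-DOSP)4 (dirhodium tetrakis[(S)-N-(4-dodecylbenzenesulfonyl)prolinate], 1 mol %), hexanes, −40 °C, slow addition of 5 (2.5 equiv); then toluene, 100 °C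
Reagents that add atoms: none
Why: Rh2(S-DOSP)4 converts 5 into a donor/acceptor vinylcarbenoid that cyclopropanates the only electron-rich and unhindered double bond of 3 (the 1-ethoxyvinyl group C6=C7; the ring alkene is a tetrasubstituted enone), closing the three-membered ring of 6 in a [2+1] addition with the carbenoid vinyl group cis to the cyclopentenyl group. On heating, 6 undergoes the divinylcyclopropane (Cope) rearrangement through the obligatory boat transition state: the donor–acceptor C6–C8 bond breaks and C1–C10 forms, which closes the seven-membered ring as a [3,3]-sigmatropic ring expansion. The closest known reaction type is this tandem cyclopropanation/Cope sequence (the formal [4+3] cycloaddition of vinylcarbenoids) with 2-oxygenated and terminally disubstituted dienes, including cases that form quaternary carbons. The only stereocentre of 7, quaternary C1 (C8a), is fixed by chirality transfer: the catalyst sets C6 and C8 of 6 by choosing the carbenoid face, and the suprafacial boat geometry lets only one face of the ring alkene reach C10, so (1S,2R)-6 should give (8aR)-7. The step needs chemoselectivity for the enol ether (secured by its nucleophilicity and accessibility), attack at the carbenoid carbon and not at the vinyl terminus (hydrocarbon solvent, prolinate catalyst), and a concerted, not zwitterionic, ring opening (non-polar medium). The C15 methyl points inward in the boat and slows the shift, hence the heating, while the ethoxy donor on C6, the ester acceptor on C8 and the enone β-carbon C1 polarise the shift in the productive direction.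

Step 4
Reactants: 7 methyl (8aR)-4-ethoxy-8a-methyl-3-oxo-1,2,3,5,8,8a-hexahydroazulene-6-carboxylate
Product: 9 methyl (8aR)-8a-methyl-4-oxo-3-(propan-2-yl)-1,2,4,5,8,8a-hexahydroazulene-6-carboxylate, via tertiary allylic alcohol 8 (not isolated)
Conditions: iPrMgCl, CeCl3, THF, −78 °C; then 1 M aqueous HCl, 0 °C, short contact
Reagents that add atoms: isopropylmagnesium chloride, CC(C)[Mg]Cl; water, O
Why: Stork–Danheiser sequence: iPrCeCl2 adds 1,2 to the vinylogous-ester carbonyl C4 at −78 °C, where a conjugated methyl ester is not attacked and enolisation is suppressed; dilute acid then ionises 8, water adds at C6 and ethanol is lost, giving the transposed enone. The C4 stereocentre of 8 is destroyed, so its configuration is irrelevant, and C1 is untouched.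

Step 5
Reactants: 9 methyl (8aR)-8a-methyl-4-oxo-3-(propan-2-yl)-1,2,4,5,8,8a-hexahydroazulene-6-carboxylate
Product: 10 methyl (4R,8aR)-4-hydroxy-8a-methyl-3-(propan-2-yl)-1,2,4,5,8,8a-hexahydroazulene-6-carboxylate
Conditions: (S)-2-methyl-CBS-oxazaborolidine (20 mol %), catecholborane, toluene, −78 °C
Reagents that add atoms: none
Why: Corey–Bakshi–Shibata reduction: the ketone binds the catalyst through the lone pair on the side of its small substituent (C7H2), away from the tetrasubstituted alkenyl carbon C5, and hydride is delivered under catalyst control; the (S)-catalyst should give the 6R (β) alcohol. Catecholborane at −78 °C leaves the conjugated ester and both alkenes alone, and early reduction removes the ketone that could pull C8=C9 into conjugation.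

Step 6
Reactants: 10 methyl (4R,8aR)-4-hydroxy-8a-methyl-3-(propan-2-yl)-1,2,4,5,8,8a-hexahydroazulene-6-carboxylate
Product: 11 methyl (1R,4R,5S,6R)-4,5-epoxy-6-hydroxydauc-8-en-14-oate (4β,5β-epoxide)
Conditions: VO(acac)2 (5 mol %), t-BuOOH, CH2Cl2, 0 °C
Reagents that add atoms: tert-butyl hydroperoxide, CC(C)(C)OO
Why: Hydroxyl-directed epoxidation of an allylic alcohol: H-6 eclipses the alkene plane (allylic 1,3-strain with the isopropyl group), so the C6 vanadate ester stands over the β face of the tetrasubstituted C4=C5 bond and delivers oxygen there, setting C4 (O β, isopropyl α). The ester-deactivated and only homoallylic C8=C9 bond should not react.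

Step 7
Reactants: 11 methyl (1R,4R,5S,6R)-4,5-epoxy-6-hydroxydauc-8-en-14-oate
Product: 12 methyl (1R,4R,5S,6R)-4,6-dihydroxydauc-8-en-14-oate
Conditions: Cp2TiCl2 (20 mol %), Zn, 2,4,6-collidine hydrochloride, 1,4-cyclohexadiene, THF, rt
Reagents that add atoms: none
Why: Reductive opening of a 2,3-epoxy alcohol by the trivalent titanium complex Cp2TiCl formed in situ (Nugent–RajanBabu reaction, catalytic protocol): titanium held by the C6 oxygen cleaves the proximal C5–O bond, as in the known conversion of 2,3-epoxy alcohols into 1,3-diols, and the tertiary C5 radical takes hydrogen from 1,4-cyclohexadiene. The β face of that radical carries the angular methyl and both oxygen substituents, so hydrogen should arrive from the α face and make the ring fusion trans; C4 keeps its oxygen with retention.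

Step 8
Reactants: 12 methyl (1R,4R,5S,6R)-4,6-dihydroxydauc-8-en-14-oate
Product: 13 (1R,4R,5S,6R)-dauc-8-ene-4,6,14-triol
Conditions: iBu2AlH (DIBAL-H, 5 equiv), CH2Cl2, −78 → 0 °C; potassium sodium tartrate work-up
Reagents that add atoms: none
Why: 1,2-Reduction of the conjugated ester to the primary allylic alcohol; the two existing hydroxyls ride through as aluminium alkoxides and no stereocentre is touched.

Step 9
Reactants: 13 (1R,4R,5S,6R)-dauc-8-ene-4,6,14-triol
Product: 15 (1R,4R,5S,6R)-dauc-8-ene-4,6-diol, via allylic mesylate 14 (not isolated)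
Conditions: MsCl (1.05 equiv), Et3N, THF, −40 °C; then LiEt3BH, −40 → 0 °C
Reagents that add atoms: none
Why: The unhindered primary allylic hydroxyl is mesylated selectively beside the axial secondary and the tertiary hydroxyl, and LiEt3BH displaces the mesylate by direct SN2 hydride attack at the primary carbon, which leaves C8=C9 in place. Closure of the C6 alkoxide onto C14 would create a bridgehead alkene and should not compete.

Step 10
Reactants: 16 4-acetoxy-3-methoxybenzoic acid
Product: 17 4-acetoxy-3-methoxybenzoyl chloride
Conditions: (COCl)2, DMF (cat.), CH2Cl2, 0 °C → rt; volatiles removed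
Reagents that add atoms: oxalyl chloride, ClC(=O)C(Cl)=O
Why: Standard acid chloride formation through the chloroiminium species; the aryl acetate is stable to these conditions.

Step 11
Reactants: 15 (1R,4R,5S,6R)-dauc-8-ene-4,6-diol; 17 4-acetoxy-3-methoxybenzoyl chloride
Product: 18 (1R,4R,5S,6R)-4-hydroxydauc-8-en-6-yl 4-acetoxy-3-methoxybenzoate
Conditions: Et3N, DMAP (1 equiv), CH2Cl2, rt → 40 °C
Reagents that add atoms: none
Why: DMAP-mediated acylation through the acylpyridinium ion; only the secondary C6 hydroxyl can react, the tertiary C4 hydroxyl is inert, and C6 keeps its configuration because its C–O bond is not broken.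

Step 12
Reactants: 18 (1R,4R,5S,6R)-4-hydroxydauc-8-en-6-yl 4-acetoxy-3-methoxybenzoate
Product: 19 (1R,4R,5S,6R,8R,9S)-8,9-epoxy-4-hydroxydaucan-6-yl 4-acetoxy-3-methoxybenzoate
Conditions: mCPBA, NaHCO3, CH2Cl2, 0 °C
Reagents that add atoms: 3-chloroperbenzoic acid, OOC(=O)c1cccc(Cl)c1
Why: Prilezhaev epoxidation of the only alkene: the β face of C8=C9 is screened by the angular methyl and the pseudo-axial C6 aroyloxy group, so the peracid should attack the α face and set C8 (R) and C9 (S) together. The bicarbonate buffer protects the epoxide and the acetate keeps the phenol inert.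

Step 13
Reactants: 19 (1R,4R,5S,6R,8R,9S)-8,9-epoxy-4-hydroxydaucan-6-yl 4-acetoxy-3-methoxybenzoate
Product: 20 (1R,4R,5S,6R,8R,9S)-8,9-epoxy-4-hydroxydaucan-6-yl 4-hydroxy-3-methoxybenzoate (target)
Conditions: pyrrolidine (1.5 equiv), CH2Cl2, 0 °C
Reagents that add atoms: none
Why: Aminolysis of the aryl acetate, an activated ester, is fast at 0 °C, whereas the hindered secondary aryl ester and the trisubstituted epoxide should not react.

## Compound list

1 | 2-bromo-3-methylcyclopent-2-en-1-one | CC1=C(Br)C(=O)CC1 | starting material
2 | tributyl(1-ethoxyethenyl)stannane | CCOC(=C)[Sn](CCCC)(CCCC)CCCC | starting material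
3 | 2-(1-ethoxyethenyl)-3-methylcyclopent-2-en-1-one | CCOC(=C)C1=C(C)CCC1=O | intermediate
4 | methyl but-3-enoate | C=CCC(=O)OC | starting material
5 | methyl 2-diazobut-3-enoate | C=CC(=[N+]=[N-])C(=O)OC | intermediate
6 | methyl (1S,2R)-1-ethenyl-2-ethoxy-2-(2-methyl-5-oxocyclopent-1-en-1-yl)cyclopropane-1-carboxylate | C=C[C@@]1(C(=O)OC)C[C@@]1(OCC)C2=C(C)CCC2=O | intermediate (not isolated)
7 | methyl (8aR)-4-ethoxy-8a-methyl-3-oxo-1,2,3,5,8,8a-hexahydroazulene-6-carboxylate | COC(=O)C1=CC[C@@]2(C)CCC(=O)C2=C(OCC)C1 | intermediate
8 | methyl (8aR)-4-ethoxy-3-hydroxy-8a-methyl-3-(propan-2-yl)-1,2,3,5,8,8a-hexahydroazulene-6-carboxylate (both C3 epimers; this centre is destroyed in the same step) | COC(=O)C1=CC[C@@]2(C)CCC(O)(C(C)C)C2=C(OCC)C1 | intermediate (not isolated)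
9 | methyl (8aR)-8a-methyl-4-oxo-3-(propan-2-yl)-1,2,4,5,8,8a-hexahydroazulene-6-carboxylate | COC(=O)C1=CC[C@@]2(C)CCC(C(C)C)=C2C(=O)C1 | intermediate
10 | methyl (4R,8aR)-4-hydroxy-8a-methyl-3-(propan-2-yl)-1,2,4,5,8,8a-hexahydroazulene-6-carboxylate | COC(=O)C1=CC[C@@]2(C)CCC(C(C)C)=C2[C@H](O)C1 | intermediate
11 | methyl (1R,4R,5S,6R)-4,5-epoxy-6-hydroxydauc-8-en-14-oate | COC(=O)C1=CC[C@@]2(C)CC[C@]3(C(C)C)O[C@]23[C@H](O)C1 | intermediate
12 | methyl (1R,4R,5S,6R)-4,6-dihydroxydauc-8-en-14-oate | COC(=O)C1=CC[C@@]2(C)CC[C@@](O)(C(C)C)[C@@H]2[C@H](O)C1 | intermediate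
13 | (1R,4R,5S,6R)-dauc-8-ene-4,6,14-triol | OCC1=CC[C@@]2(C)CC[C@@](O)(C(C)C)[C@@H]2[C@H](O)C1 | intermediate
14 | (1R,4R,5S,6R)-4,6-dihydroxydauc-8-en-14-yl methanesulfonate | CS(=O)(=O)OCC1=CC[C@@]2(C)CC[C@@](O)(C(C)C)[C@@H]2[C@H](O)C1 | intermediate (not isolated)
15 | (1R,4R,5S,6R)-dauc-8-ene-4,6-diol | CC1=CC[C@@]2(C)CC[C@@](O)(C(C)C)[C@@H]2[C@H](O)C1 | intermediate
16 | 4-acetoxy-3-methoxybenzoic acid | CC(=O)Oc1ccc(cc1OC)C(=O)O | starting material
17 | 4-acetoxy-3-methoxybenzoyl chloride | CC(=O)Oc1ccc(cc1OC)C(Cl)=O | intermediate
18 | (1R,4R,5S,6R)-4-hydroxydauc-8-en-6-yl 4-acetoxy-3-methoxybenzoate | COc1cc(C(=O)O[C@@H]2CC(C)=CC[C@@]3(C)CC[C@@](O)(C(C)C)[C@H]23)ccc1OC(C)=O | intermediate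
19 | (1R,4R,5S,6R,8R,9S)-8,9-epoxy-4-hydroxydaucan-6-yl 4-acetoxy-3-methoxybenzoate | COc1cc(C(=O)O[C@@H]2C[C@@]3(C)O[C@H]3C[C@@]3(C)CC[C@@](O)(C(C)C)[C@H]23)ccc1OC(C)=O | intermediate
20 | (1R,4R,5S,6R,8R,9S)-8,9-epoxy-4-hydroxydaucan-6-yl 4-hydroxy-3-methoxybenzoate | COc1cc(C(=O)O[C@@H]2C[C@@]3(C)O[C@H]3C[C@@]3(C)CC[C@@](O)(C(C)C)[C@H]23)ccc1O | target

## Step count and least certain steps

Total: 13 steps. Longest linear sequence: 11 steps (steps 1, 3–9, 11–13); steps 2 and 10 are side branches.

Step 3 (key step). The enol ether may attack the unsubstituted vinyl terminus of the carbenoid instead of the carbenoid carbon, or the donor–acceptor cyclopropane may open to a zwitterion before the shift; either process leads to five-membered-ring closure and erodes enantiopurity. The inward methyl group may also slow the Cope step enough for these pathways to compete. Fallback, from 3 back to 7: methyl acetoacetate is converted by diazo transfer into methyl 2-diazo-3-oxobutanoate F1 and silylated (TBSOTf, Et3N) to the stable siloxyvinyl diazo ester methyl 3-[(tert-butyldimethylsilyl)oxy]-2-diazobut-3-enoate F2. Its carbenoid reacts cleanly at the carbenoid carbon, and with 3 and Rh2(S-PTAD)4 it should give the 7-siloxy cycloadduct F3. CsF and N-phenylbis(trifluoromethanesulfonimide) convert the silyl enol ether of F3 into the enol triflate F4, and reduction with Pd(OAc)2/PPh3, HCO2H and Et3N removes the triflate to give 7.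

Step 7. Homolysis may occur at C4–O instead of C5–O, the C5 radical may lose H-6 instead of taking up hydrogen, or hydrogen may be delivered to the β face and give the cis fusion. Fallback, from 11 back to 12, working at the ketone level with two-electron chemistry: Dess–Martin oxidation of 11 gives the epoxy ketone methyl (1R,4R,5R)-4,5-epoxy-6-oxodauc-8-en-14-oate F9. SmI2 (THF/MeOH, −78 °C) cleaves its Cα–O bond and protonation of the enolate from the α face gives the hydroxy ketone methyl (1R,4R,5R)-4-hydroxy-6-oxodauc-8-en-14-oate F10. LiB(sec-Bu)3H then reduces C6 from the α face, anti to the syn-axial angular methyl, to give 12.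

Step 4. The organocerium reagent may attack the methyl ester in competition with the deactivated carbonyl, and during acidic unmasking the C8=C9 bond may migrate into conjugation with the new ketone. Fallback, from 7 back to 9, masking the ester as its own carboxylate: LiOH hydrolysis gives the acid (8aR)-4-ethoxy-8a-methyl-3-oxo-1,2,3,5,8,8a-hexahydroazulene-6-carboxylic acid F5. Excess iPrCeCl2 adds to its lithium salt, and brief acid treatment gives the enone acid (8aR)-8a-methyl-4-oxo-3-(propan-2-yl)-1,2,4,5,8,8a-hexahydroazulene-6-carboxylic acid F6. Neutral methylation with trimethylsilyldiazomethane returns 9.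

Step 5. The isopropyl group twists the carbonyl out of conjugation, so an intrinsic facial bias of the substrate may override the catalyst and lower the selectivity at C6, which would then propagate to C4 and C5. Fallback, from 9 back to 10, correcting by inversion instead of by catalyst control: Luche reduction (NaBH4, CeCl3) under substrate control; if it gives mainly the epimeric alcohol methyl (4S,8aR)-4-hydroxy-8a-methyl-3-(propan-2-yl)-1,2,4,5,8,8a-hexahydroazulene-6-carboxylate F7, Mitsunobu reaction with 4-nitrobenzoic acid gives the inverted ester methyl (4R,8aR)-8a-methyl-4-[(4-nitrobenzoyl)oxy]-3-(propan-2-yl)-1,2,4,5,8,8a-hexahydroazulene-6-carboxylate F8, and K2CO3 in methanol releases 10.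

Step 12. Facial selectivity may be poor if the seven-membered ring adopts a conformation that exposes the β face, and the acid by-product may open the epoxide. Fallback, from 18 directly to 20, delivering oxygen to the face opposite to the one an electrophile prefers: N-bromosuccinimide in aqueous THF forms the bromonium ion on the more accessible face and water opens it anti at the tertiary C8, giving the bromohydrin (1R,4R,5S,6R,8R,9R)-9-bromo-4,8-dihydroxydaucan-6-yl 4-acetoxy-3-methoxybenzoate F11. K2CO3 in methanol then closes the α-epoxide with inversion at C9 and cleaves the phenol acetate in the same operation, giving 20.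

## Further compounds

F1 | step 3 | methyl 2-diazo-3-oxobutanoate | COC(=O)C(=[N+]=[N-])C(C)=O
F2 | step 3 | methyl 3-[(tert-butyldimethylsilyl)oxy]-2-diazobut-3-enoate | COC(=O)C(=[N+]=[N-])C(=C)O[Si](C)(C)C(C)(C)C
F3 | step 3 | methyl (8aR)-7-[(tert-butyldimethylsilyl)oxy]-4-ethoxy-8a-methyl-3-oxo-1,2,3,5,8,8a-hexahydroazulene-6-carboxylate | COC(=O)C1=C(O[Si](C)(C)C(C)(C)C)C[C@@]2(C)CCC(=O)C2=C(OCC)C1
F4 | step 3 | methyl (8aR)-4-ethoxy-8a-methyl-3-oxo-7-[(trifluoromethanesulfonyl)oxy]-1,2,3,5,8,8a-hexahydroazulene-6-carboxylate | COC(=O)C1=C(OS(=O)(=O)C(F)(F)F)C[C@@]2(C)CCC(=O)C2=C(OCC)C1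
F5 | step 4 | (8aR)-4-ethoxy-8a-methyl-3-oxo-1,2,3,5,8,8a-hexahydroazulene-6-carboxylic acid | OC(=O)C1=CC[C@@]2(C)CCC(=O)C2=C(OCC)C1
F6 | step 4 | (8aR)-8a-methyl-4-oxo-3-(propan-2-yl)-1,2,4,5,8,8a-hexahydroazulene-6-carboxylic acid | OC(=O)C1=CC[C@@]2(C)CCC(C(C)C)=C2C(=O)C1
F7 | step 5 | methyl (4S,8aR)-4-hydroxy-8a-methyl-3-(propan-2-yl)-1,2,4,5,8,8a-hexahydroazulene-6-carboxylate | COC(=O)C1=CC[C@@]2(C)CCC(C(C)C)=C2[C@@H](O)C1
F8 | step 5 | methyl (4R,8aR)-8a-methyl-4-[(4-nitrobenzoyl)oxy]-3-(propan-2-yl)-1,2,4,5,8,8a-hexahydroazulene-6-carboxylate | COC(=O)C1=CC[C@@]2(C)CCC(C(C)C)=C2[C@H](OC(=O)c3ccc(cc3)[N+](=O)[O-])C1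
F9 | step 7 | methyl (1R,4R,5R)-4,5-epoxy-6-oxodauc-8-en-14-oate | COC(=O)C1=CC[C@@]2(C)CC[C@]3(C(C)C)O[C@]23C(=O)C1
F10 | step 7 | methyl (1R,4R,5R)-4-hydroxy-6-oxodauc-8-en-14-oate | COC(=O)C1=CC[C@@]2(C)CC[C@@](O)(C(C)C)[C@@H]2C(=O)C1
F11 | step 12 | (1R,4R,5S,6R,8R,9R)-9-bromo-4,8-dihydroxydaucan-6-yl 4-acetoxy-3-methoxybenzoate | COc1cc(C(=O)O[C@@H]2C[C@@](C)(O)[C@H](Br)C[C@@]3(C)CC[C@@](O)(C(C)C)[C@H]23)ccc1OC(C)=O
A1 | alternative 1 | (1R,2S,3R)-2-[(1R)-1-hydroxy-3-methylbut-3-en-1-yl]-3-methyl-1-(propan-2-yl)-3-(prop-2-en-1-yl)cyclopentan-1-ol | C=CC[C@@]1(C)CC[C@@](O)(C(C)C)[C@@H]1[C@H](O)CC(C)=C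
A2 | alternative 2 | (1E,3R)-1-[(tert-butyldimethylsilyl)oxy]-6-methyl-1-[(1R,2R)-2-methylcyclopropyl]-3-(propan-2-yl)hepta-1,6-dien-3-ol | C=C(C)CC[C@@](O)(C(C)C)/C=C(/O[Si](C)(C)C(C)(C)C)[C@@H]1C[C@H]1C
A3 | alternative 2 | trans-fused 6-[(tert-butyldimethylsilyl)oxy]dauc-6-en-4β-ol (H-5 α, C15 methyl β, C8–C9 saturated) | C[C@@H]1CC[C@@]2(C)CC[C@@](O)(C(C)C)[C@@H]2C(O[Si](C)(C)C(C)(C)C)=C1
A4 | alternative 3 | (6R)-3,6-dimethyl-6-(4-methyl-3-oxopentyl)cyclohept-3-en-1-one | CC(C)C(=O)CC[C@]1(C)CC=C(C)CC(=O)C1
A5 | alternative 3 | (1R,4R,5R)-4-hydroxydauc-8-en-6-one | CC1=CC[C@@]2(C)CC[C@@](O)(C(C)C)[C@@H]2C(=O)C1
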